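Its constants belong to no real substance; the flask was simulated.

You asked for a quick number.

left-handed substrate 20 mM; reagent 2.00 equiv; precatalyst 19 mol%; right-handed substrate 20 mM

    reagent + free catalyst + left-handed substrate → free catalyst + left-handed product (k1 = 860 L² mol⁻² s⁻¹)
    2 free catalyst → spent catalyst (k2 = 28 L mol⁻¹ s⁻¹)
    precatalyst ⇌ free catalyst (K3 = 0.42, k3 = 0.027 s⁻¹)
    reagent + free catalyst + right-handed substrate → free catalyst + right-handed product (k4 = 370 L² mol⁻² s⁻¹)

- free catalyst is single-handed; left-handed substrate and right-handed substrate are mirror images of each other, charged as a racemate, each of them at the stated concentration
- for a step with 2 of a species take k times the square, and two of it per event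
- a form made of two catalysts counts as two
- charge of left-handed substrate (flask): 20 mM

- the form that holds most of the catalyst when 5.0% of the left-handed substrate and right-handed substrate together are converted (free catalyst / spent catalyst / precatalyst)
- its share of the catalyst then

I reckoned it by one area. The catalyst went in as precatalyst, 3.80 mM of it, and the mark meant 2.00 mM of substrate converted. At the start precatalyst fed free catalyst at 0.103 mM s⁻¹, so I let c(free catalyst) climb in a straight line. With reagent and both substrates held at their charge (pseudo-first-order), each free catalyst turned over at 0.984 s⁻¹. Substrate converted was therefore the triangle under that line: turnover times feed times t squared, divided by 2.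

Setting this equal to the mark gave 6.29 s. This is the ramp time, the time to reach a set conversion while catalyst is fed in at a steady rate and reagent and substrates are held at their charge. By then the ramp had released 17.0% of the catalyst, and squaring the same line for the pairing step put 1.29% into spent catalyst. So the largest holder was precatalyst, at 83.0%. On that line the return step reached half of the release, so I took my time as early.

Your forecast named precatalyst at 86%, a little more than my share, and said “Free catalyst is released slowly”.

This flask reached 5.0% at 7.33 s, later than the ramp time, with precatalyst at 85.4%, so your forecast held. Free catalyst then stood at 13.4% and spent catalyst at 1.16%. On the ramp, conversion grows with the square of time, so at 0.800 s the ramp time gave 0.0809%, and this flask held 0.0787% as left-handed and right-handed product together.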